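**Retrosynthetic overview**

- The strategy rests on the 2-pyranone ring (O1, C2 to C6): C2(=O)–C3(OMe)=C4(OMe) is the dimethoxy-enone unit of dimethyl squarate, and C5(Me)–C6(side chain, bound to O1) is a methyl-bearing carbon that has been acylated by the side-chain acid.
- Disconnect C5–C6 (C-acylation at C4 of a squarate-derived cyclobutenone) and O1–C2 (4π ring opening, then 6π oxa-closure). The pyranone is the only ring made, and it is made last.
- Cyclobutenone 3 comes from dimethyl squarate by MeLi addition and ionic hydrogenation.
- Acyl imidazole 11 comes from (6-bromohexyl)benzene by acetylide alkylation, zirconium-catalysed methylalumination with oxirane opening (sets the E alkene), oxidation and carbonyldiimidazole activation.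

Key step: step 7

Remark: the only stereo-element of lehualide E is the E trisubstituted alkene; the cyclobutenone intermediates are racemic and their sp3 centre disappears in step 7.

**Step 1**
Reactants: 1 dimethyl squarate
Product: 2 4-hydroxy-2,3-dimethoxy-4-methylcyclobut-2-en-1-one (racemic)
Conditions: MeLi (1.05 equiv), THF, −78 °C; sat. aq NH4Cl
Reagents that add atoms: methyllithium, C[Li]
Why: 1,2-addition of an organolithium to one carbonyl of a squarate ester should stop at the mono-adduct because the remaining carbonyl is a deactivated vinylogous ester; the new carbinol centre forms as a racemate and is removed later.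

**Step 2**
Reactants: 2 4-hydroxy-2,3-dimethoxy-4-methylcyclobut-2-en-1-one
Product: 3 2,3-dimethoxy-4-methylcyclobut-2-en-1-one (racemic)
Conditions: Et3SiH (3 equiv), BF3·OEt2 (Lewis acid promoter), CH2Cl2, −78 → −20 °C
Reagents that add atoms: none
Why: ionic hydrogenation, in which BF3 ionises the tertiary hydroxyl to a cyclobutenyl cation that is in effect an O-methylated enone (oxocarbenium at C2, cationic terminus at C4) and the silane should deliver hydride in the conjugate sense to C4, as in acid-mediated silane reduction of enones; the C4 centre is racemic and is lost in step 7.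

**Step 3**
Reactants: 4 (6-bromohexyl)benzene
Product: 5 8-phenyloct-1-yne
Conditions: LiC≡CH·H2NCH2CH2NH2 (lithium acetylide–ethylenediamine complex), DMSO, 0 °C → rt
Reagents that add atoms: lithium acetylide (ethylenediamine complex), [Li]C#C
Why: SN2 alkylation of lithium acetylide by a primary bromide in a dipolar aprotic solvent.

**Step 4**
Reactants: 5 8-phenyloct-1-yne; 6 oxirane
Product: 9 (3E)-4-methyl-10-phenyldec-3-en-1-ol, via alkenyldimethylalane 7 (not isolated), via lithium alkenylaluminate 8 (not isolated)
Conditions: Me3Al, Cp2ZrCl2 (cat.), CH2Cl2, rt; excess Me3Al removed in vacuo; n-BuLi, THF/hexane, 0 °C; oxirane, −30 → 0 °C; 1 M HCl work-up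
Reagents that add atoms: trimethylaluminium, C[Al](C)C
Why: Negishi zirconium-catalysed syn-methylalumination places methyl and aluminium cis on the terminal alkyne, which fixes the E geometry, and the derived lithium aluminate should transfer the alkenyl group with retention in an SN2 opening of oxirane.

**Step 5**
Reactants: 9 (3E)-4-methyl-10-phenyldec-3-en-1-ol
Product: 10 (3E)-4-methyl-10-phenyldec-3-enoic acid
Conditions: TEMPO (cat.), PhI(OAc)2 (2.2 equiv), MeCN/H2O 1:1, rt
Reagents that add atoms: water, O
Why: nitroxyl-catalysed oxidation with PhI(OAc)2 takes a primary alcohol through the aldehyde hydrate to the acid under near-neutral conditions, which should leave the β,γ-alkene in place.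

**Step 6**
Reactants: 10 (3E)-4-methyl-10-phenyldec-3-enoic acid
Product: 11 1-[(3E)-4-methyl-10-phenyldec-3-enoyl]-1H-imidazole
Conditions: 1,1'-carbonyldiimidazole (1.1 equiv), CH2Cl2, 0 °C → rt; quick ice-water wash, dry, use at once
Reagents that add atoms: 1,1'-carbonyldiimidazole, O=C(n1ccnc1)n1ccnc1
Why: acid activation with carbonyldiimidazole gives the N-acylimidazole with loss of CO2 and imidazole, and the imidazole is washed out because its N–H would protonate the enolate of step 7.

**Step 7**
Reactants: 3 2,3-dimethoxy-4-methylcyclobut-2-en-1-one; 11 1-[(3E)-4-methyl-10-phenyldec-3-enoyl]-1H-imidazole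
Product: 15 lehualide E, via lithium enolate 12 (not isolated), via 4-acylcyclobutenone 13 (not isolated), via acylvinylketene 14 (not isolated)
Conditions: lithium 2,2,6,6-tetramethylpiperidide (LiTMP, 1.05 equiv), THF, −78 °C, slow addition of 3; then 11, −78 °C; AcOH, −78 °C; cold aqueous wash; toluene, 80 °C
Reagents that add atoms: none
Why: Proposed new method: LiTMP (chosen over a silylamide because the anion is formally a cyclobutadienolate and poorly stabilised) should remove the C4 proton of 3, the enolate 12 should be acylated on carbon by 11 in a Claisen-type acylation to give 13, and after a cold acidic quench and removal of imidazole, 13 should undergo conrotatory 4π opening of its C1–C4 bond to the acylvinylketene 14. Ketene 14 then closes the pyranone ring between the acyl oxygen and the ketene carbon (O1–C2) by a thermally allowed 6π oxa-electrocyclisation that needs no base or leaving group. The closest known reaction types are the C-acylation of ketone lithium enolates by N-acylimidazoles, the thermal opening of 4-substituted cyclobutenones to vinylketenes and the closure of ketenes bearing a cis acyl group to 2-pyranones. No stereocentre is created: the quaternary centre of 13 is lost on ring opening and the E alkene of the side chain is not involved. The step needs C- over O-acylation (O-acylation would give an antiaromatic acyloxycyclobutadiene), attack through the methyl-bearing carbon and not through the methoxy-bearing C2 of the ambident anion (the π-donor methoxy group at C2 should polarise the HOMO toward C4, and C4 attack keeps the dimethoxy vinylogous ester), and acylation faster than proton transfer from the allylic CH2 of 11 (−78 °C, no excess base, acidic quench before warming). Inward rotation of the acceptor acyl group with outward rotation of methyl is the expected torquoselectivity, and because cyclobutenone–vinylketene interconversion is reversible, a ketene with the acyl group outside should return to 13 and be funnelled to the pyranone.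

**Compound list**

1 | dimethyl squarate (3,4-dimethoxycyclobut-3-ene-1,2-dione) | COC1=C(OC)C(=O)C1=O | starting material
2 | 4-hydroxy-2,3-dimethoxy-4-methylcyclobut-2-en-1-one (racemic) | COC1=C(OC)C(C)(O)C1=O | intermediate
3 | 2,3-dimethoxy-4-methylcyclobut-2-en-1-one (racemic) | COC1=C(OC)C(C)C1=O | intermediate
4 | (6-bromohexyl)benzene | BrCCCCCCc1ccccc1 | starting material
5 | 8-phenyloct-1-yne | C#CCCCCCCc1ccccc1 | intermediate
6 | oxirane | C1CO1 | starting material
7 | dimethyl[(1E)-2-methyl-8-phenyloct-1-en-1-yl]alane | C[Al](C)/C=C(\C)CCCCCCc1ccccc1 | intermediate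
8 | lithium butyl(dimethyl)[(1E)-2-methyl-8-phenyloct-1-en-1-yl]aluminate | [Li+].CCCC[Al-](C)(C)/C=C(\C)CCCCCCc1ccccc1 | intermediate
9 | (3E)-4-methyl-10-phenyldec-3-en-1-ol | OCC/C=C(\C)CCCCCCc1ccccc1 | intermediate
10 | (3E)-4-methyl-10-phenyldec-3-enoic acid | OC(=O)C/C=C(\C)CCCCCCc1ccccc1 | intermediate
11 | 1-[(3E)-4-methyl-10-phenyldec-3-enoyl]-1H-imidazole | O=C(C/C=C(\C)CCCCCCc1ccccc1)n1ccnc1 | intermediate
12 | lithium 2,3-dimethoxy-4-methylcyclobuta-1,3-dien-1-olate (enolate of 3) | COC1=C(OC)C(C)=C1O[Li] | intermediate
13 | 2,3-dimethoxy-4-methyl-4-[(3E)-4-methyl-10-phenyldec-3-enoyl]cyclobut-2-en-1-one (racemic) | COC1=C(OC)C(C)(C(=O)C/C=C(\C)CCCCCCc2ccccc2)C1=O | intermediate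
14 | (3E,7E)-2,3-dimethoxy-4,8-dimethyl-14-phenyltetradeca-1,3,7-triene-1,5-dione (acyl group cis to the ketene-bearing carbon) | O=C=C(OC)/C(OC)=C(/C)C(=O)C/C=C(\C)CCCCCCc1ccccc1 | intermediate
15 | lehualide E, 3,4-dimethoxy-5-methyl-6-[(2E)-3-methyl-9-phenylnon-2-en-1-yl]-2H-pyran-2-one | COc1c(C)c(C/C=C(\C)CCCCCCc2ccccc2)oc(=O)c1OC | target

**Step count**

Total: 7 steps. Longest linear sequence: 5 steps (steps 3, 4, 5, 6, 7).

**Steps most likely to fail**

1. Step 7 (proposed new method). Three processes may defeat it:
   - deprotonation at C4 may be incomplete or may not occur, because the anion is formally antiaromatic;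
   - the ambident anion may be acylated through its methoxy-bearing terminus, which would lead to the isomeric substitution pattern on the pyranone;
   - proton transfer from the allylic CH2 of the acyl donor may outrun acylation and move the alkene into conjugation.

   Fallback by known chemistry, setting out from 11 and returning at 15. Methyl 2-methoxy-3-oxopentanoate F1 is made by Claisen acylation of methyl methoxyacetate with propanoyl chloride (LiHMDS, THF, −78 °C). It is converted into its dianion (NaH, then n-BuLi, THF, 0 → −78 °C) and acylated at the terminal carbon by 11 to give methyl (7E)-2-methoxy-4,8-dimethyl-3,5-dioxo-14-phenyltetradec-7-enoate F2. DBU in toluene should close F2, by attack of the enol oxygen on the ester, to 4-hydroxy-3-methoxy-5-methyl-6-[(2E)-3-methyl-9-phenylnon-2-en-1-yl]-2H-pyran-2-one F3. O-methylation of the 4-hydroxyl with Me2SO4 and K2CO3 in acetone, conditions that favour the 4-methoxy-2-pyranone, should give 15.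

2. Step 2. Hydride may be delivered to the methoxy-bearing terminus of the cyclobutenyl cation, or the cation may lose its O-methyl group and collapse to the cyclobutenedione before it is reduced.

   Fallback, setting out from 2 and returning at enolate 12. Aqueous HCl in CH2Cl2 rearranges 2 to 3-methoxy-4-methylcyclobut-3-ene-1,2-dione F4. LiAlH(OtBu)3 (THF, −78 °C) should add hydride to the more electrophilic carbonyl, the one next to the methoxy-bearing carbon, giving 4-hydroxy-3-methoxy-2-methylcyclobut-2-en-1-one F5. MeI and Ag2O give 3,4-dimethoxy-2-methylcyclobut-2-en-1-one F6, in which the positions of hydrogen, methyl and methoxy are fixed without ambiguity. Deprotonation of F6 at its C4 with LiTMP gives the same delocalised anion as deprotonation of 3, so the route is rejoined at 12.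

3. Step 5. The β,γ-double bond may migrate into conjugation at the aldehyde stage, or the electron-rich trisubstituted alkene may be attacked by the oxidant.

   Fallback, setting out from alkenylalane 7 (generated from 5 as in step 4) and returning at 10. Iodinolysis (I2, THF, −30 °C) gives [(7E)-8-iodo-7-methyloct-7-en-1-yl]benzene F7 with retention. Cross-coupling of F7 with the Reformatsky reagent BrZnCH2CO2tBu under Pd(PPh3)4 (zerovalent palladium) in THF gives tert-butyl (3E)-4-methyl-10-phenyldec-3-enoate F8. CF3CO2H in CH2Cl2 cleaves the tert-butyl ester to 10 without base, so no oxidation of a homoallylic alcohol is needed.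

**Further compounds**

F1 | step 7 | methyl 2-methoxy-3-oxopentanoate | CCC(=O)C(OC)C(=O)OC
F2 | step 7 | methyl (7E)-2-methoxy-4,8-dimethyl-3,5-dioxo-14-phenyltetradec-7-enoate | COC(=O)C(OC)C(=O)C(C)C(=O)C/C=C(\C)CCCCCCc1ccccc1
F3 | step 7 | 4-hydroxy-3-methoxy-5-methyl-6-[(2E)-3-methyl-9-phenylnon-2-en-1-yl]-2H-pyran-2-one | COc1c(O)c(C)c(C/C=C(\C)CCCCCCc2ccccc2)oc1=O
F4 | step 2 | 3-methoxy-4-methylcyclobut-3-ene-1,2-dione | COC1=C(C)C(=O)C1=O
F5 | step 2 | 4-hydroxy-3-methoxy-2-methylcyclobut-2-en-1-one (racemic) | COC1=C(C)C(=O)C1O
F6 | step 2 | 3,4-dimethoxy-2-methylcyclobut-2-en-1-one (racemic) | COC1C(=O)C(C)=C1OC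
F7 | step 5 | [(7E)-8-iodo-7-methyloct-7-en-1-yl]benzene | I/C=C(\C)CCCCCCc1ccccc1
F8 | step 5 | tert-butyl (3E)-4-methyl-10-phenyldec-3-enoate | CC(C)(C)OC(=O)C/C=C(\C)CCCCCCc1ccccc1
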